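**Retrosynthetic overview**
1. The benzene ring is bought with both bromines in place as 3,4-dibromobenzaldehyde 1; nitration ortho to the CHO group (→ 2) installs the future N1.
2. Key C–C disconnection is C2–C3 of the indole: intermolecular nitroaldol (Henry) addition of nitromethane 3 to aldehyde 2 (→ 4), then dehydration via mesylate 5 to dinitrostyrene 6.
3. Ring order: the benzene ring is preformed; the pyrrole ring is the only ring made, closed by N1–C2 bond formation in the reductive cyclisation of 6 (via 7) to 5,6-dibromoindole 8.
4. End game on the intact indole: N-methylation (sodium salt 9 → 10), then electrophilic C3 bromination to the target 11.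

Assumption: the target has no stereocentre and is achiral, so no enantiocontrol is needed; the one stereocentre made en route (in 4) is racemic and is destroyed in step 3.

**Route**

Step 1
Reactants: 1 3,4-dibromobenzaldehyde
Product: 2 4,5-dibromo-2-nitrobenzaldehyde
Conditions: KNO3 (1.05 equiv), conc. H2SO4, 0–5 °C; pour onto ice; recrystallise from EtOH
Reagents that add atoms: potassium nitrate, [K+].[O-][N+](=O)[O-]
Why: Electrophilic aromatic nitration goes para to the 3-bromine and ortho to CHO (the halogen-controlled position, as with other 3-halo- and 3,4-dihalobenzaldehydes), and the cold, stoichiometric nitrate keeps the aldehyde from being oxidised.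

Step 2
Reactants: 2 4,5-dibromo-2-nitrobenzaldehyde; 3 nitromethane
Product: 4 rac-1-(4,5-dibromo-2-nitrophenyl)-2-nitroethan-1-ol
Conditions: MeNO2 (10 equiv), Et3N (0.1 equiv), THF, 0 °C to rt; AcOH quench
Reagents that add atoms: none
Why: Henry (nitroaldol) addition of the nitronate to the strongly electrophilic o-nitrobenzaldehyde forms the C2–C3 bond; the catalytic tertiary amine avoids SNAr at the bromine para to the nitro group, and the new carbinol stereocentre is formed racemic and removed in step 3.

Step 3
Reactants: 4 rac-1-(4,5-dibromo-2-nitrophenyl)-2-nitroethan-1-ol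
Product: 6 1,2-dibromo-4-nitro-5-[(E)-2-nitroethenyl]benzene, via nitro mesylate 5 (not isolated)
Conditions: MsCl (1.2 equiv), Et3N (2.5 equiv, added slowly), CH2Cl2, −10 to 0 °C; cold dilute HCl quench
Reagents that add atoms: none
Why: O-mesylation followed by E1cB elimination of the acidic α-nitro proton gives the conjugated (E)-nitroalkene (thermodynamic geometry) at low temperature, before the base can polymerise it.

Step 4
Reactants: 6 1,2-dibromo-4-nitro-5-[(E)-2-nitroethenyl]benzene
Product: 8 5,6-dibromo-1H-indole, via amino imine 7 (not isolated)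
Conditions: Fe powder (12 equiv), silica gel, AcOH/toluene, 90 °C, N2; filter, NaHCO3 wash
Reagents that add atoms: none
Why: Reductive cyclisation of an o,β-dinitrostyrene (Nenitzescu-type): zerovalent iron in AcOH reduces both nitro groups, the aniline nitrogen adds to the side-chain imine carbon and ammonia is lost to aromatise, while the aryl C–Br bonds, which hydrogenation over palladium would cleave, are untouched.

Step 5
Reactants: 8 5,6-dibromo-1H-indole
Product: 10 5,6-dibromo-1-methyl-1H-indole, via sodium indolide 9 (not isolated)
Conditions: NaH (1.2 equiv), DMF, 0 °C, 30 min; then MeI (1.3 equiv), 0 °C to rt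
Reagents that add atoms: iodomethane, CI
Why: Irreversible deprotonation of the indole N–H and SN2 methylation of the sodium indolide in a polar aprotic solvent gives clean N-alkylation over C3-alkylation.

Step 6
Reactants: 10 5,6-dibromo-1-methyl-1H-indole
Product: 11 3,5,6-tribromo-1-methyl-1H-indole
Conditions: NBS (1.05 equiv), DMF, 0 °C to rt, dark; aqueous Na2S2O3 work-up
Reagents that add atoms: N-bromosuccinimide, O=C1CCC(=O)N1Br
Why: Electrophilic aromatic substitution at C3, the most nucleophilic position of an N-alkylindole; one equivalent of NBS leaves C2 and the deactivated benzene ring alone.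

**Compound list**
1 | 3,4-dibromobenzaldehyde | O=Cc1ccc(Br)c(Br)c1 | starting material
2 | 4,5-dibromo-2-nitrobenzaldehyde | O=Cc1cc(Br)c(Br)cc1[N+](=O)[O-] | intermediate
3 | nitromethane | C[N+](=O)[O-] | starting material
4 | rac-1-(4,5-dibromo-2-nitrophenyl)-2-nitroethan-1-ol (racemate) | OC(C[N+](=O)[O-])c1cc(Br)c(Br)cc1[N+](=O)[O-] | intermediate
5 | rac-1-(4,5-dibromo-2-nitrophenyl)-2-nitroethyl methanesulfonate (racemate) | CS(=O)(=O)OC(C[N+](=O)[O-])c1cc(Br)c(Br)cc1[N+](=O)[O-] | intermediate
6 | 1,2-dibromo-4-nitro-5-[(E)-2-nitroethenyl]benzene | O=[N+]([O-])/C=C/c1cc(Br)c(Br)cc1[N+](=O)[O-] | intermediate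
7 | 2-(2-amino-4,5-dibromophenyl)ethan-1-imine | N=CCc1cc(Br)c(Br)cc1N | intermediate
8 | 5,6-dibromo-1H-indole | Brc1cc2cc[nH]c2cc1Br | intermediate
9 | sodium 5,6-dibromoindol-1-ide | [Na+].Brc1cc2cc[n-]c2cc1Br | intermediate
10 | 5,6-dibromo-1-methyl-1H-indole | Cn1ccc2cc(Br)c(Br)cc21 | intermediate
11 | 3,5,6-tribromo-1-methyl-1H-indole | Cn1cc(Br)c2cc(Br)c(Br)cc21 | target

**Summary**
Total step count: 6. Longest linear sequence: 6 steps (1 → 2 → 4 → 6 → 8 → 10 → 11).

**Steps most likely to fail, with fallbacks**

Step 4 (reductive cyclisation; a twelve-electron reduction of a polymerisation-prone Michael acceptor). The fallback sets out from 2 and comes back at 8. Aldehyde 2 is homologated by a Wittig reaction with the ylide from (methoxymethyl)triphenylphosphonium chloride and KOtBu in THF at 0 °C to the enol ether 1,2-dibromo-4-(2-methoxyethenyl)-5-nitrobenzene F6 (E/Z mixture, both isomers usable). Fe powder in AcOH/EtOH at 80 °C then reduces only the aryl nitro group to 4,5-dibromo-2-(2-methoxyethenyl)aniline F7. In the same acidic medium the aniline adds to the protonated enol ether and methanol is lost, giving 8. This needs only a six-electron reduction and never forms a nitroalkene.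

Step 1 (nitration; risk of isomer mixtures or oxidation of the aldehyde). The fallback sets out from 1 and comes back at 8, with no nitration. Aldehyde 1 is condensed with ethyl azidoacetate (NaOEt, EtOH, −10 °C, aldol-type condensation) to ethyl (2Z)-2-azido-3-(3,4-dibromophenyl)prop-2-enoate F1. Thermolysis in refluxing xylene (Hemetsberger–Knittel nitrene insertion) gives ethyl 5,6-dibromo-1H-indole-2-carboxylate F2. Insertion into the less hindered ortho C–H bond is expected to be favoured, but a mixture is likely, and the product is purified by chromatography and crystallisation. Saponification (NaOH, EtOH/H2O, then HCl) gives 5,6-dibromo-1H-indole-2-carboxylic acid F3, and protodecarboxylation (Cu powder, quinoline, about 210 °C) gives 8.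

Step 3 (dehydration; the dinitrostyrene can polymerise or add nucleophiles under basic conditions). The fallback sets out from 2 and comes back at 6, under acidic conditions and without the nitro alcohol. Aldehyde 2 is condensed with n-butylamine (1.0 equiv, MgSO4, CH2Cl2, rt, to avoid SNAr) to the aldimine (E)-N-butyl-1-(4,5-dibromo-2-nitrophenyl)methanimine F4. Stirring F4 with nitromethane 3 in AcOH at rt to 50 °C gives Mannich-type (aza-Henry) addition to rac-N-[1-(4,5-dibromo-2-nitrophenyl)-2-nitroethyl]butan-1-amine F5, which is not isolated. F5 eliminates butylamine in the acid to give 6 directly.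

**Further compounds**
F1 | step 1 | ethyl (2Z)-2-azido-3-(3,4-dibromophenyl)prop-2-enoate | CCOC(=O)/C(N=[N+]=[N-])=C/c1ccc(Br)c(Br)c1
F2 | step 1 | ethyl 5,6-dibromo-1H-indole-2-carboxylate | CCOC(=O)c1cc2cc(Br)c(Br)cc2[nH]1
F3 | step 1 | 5,6-dibromo-1H-indole-2-carboxylic acid | OC(=O)c1cc2cc(Br)c(Br)cc2[nH]1
F4 | step 3 | (E)-N-butyl-1-(4,5-dibromo-2-nitrophenyl)methanimine | CCCC/N=C/c1cc(Br)c(Br)cc1[N+](=O)[O-]
F5 | step 3 | rac-N-[1-(4,5-dibromo-2-nitrophenyl)-2-nitroethyl]butan-1-amine | CCCCNC(C[N+](=O)[O-])c1cc(Br)c(Br)cc1[N+](=O)[O-]
F6 | step 4 | 1,2-dibromo-4-(2-methoxyethenyl)-5-nitrobenzene (E/Z mixture) | COC=Cc1cc(Br)c(Br)cc1[N+](=O)[O-]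
F7 | step 4 | 4,5-dibromo-2-(2-methoxyethenyl)aniline (E/Z mixture) | COC=Cc1cc(Br)c(Br)cc1N
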